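**Retrosynthetic overview**
1. Target 22 ⇐ bis-silyl ether 21; the last step is a buffered fluoride desilylation.
2. 21 ⇐ aryl–vinyl disconnection into arylboronate 8 and (S)-dienyl triflate 20 (Suzuki–Miyaura coupling).
3. 20 ⇐ (S)-α-angeloyloxy ketone 18 ⇐ sulcatone 14 + O-angeloyl hydroxylamine 13. The allylic C–O bond, the only stereocentre and the angelate are made together by a catalytic asymmetric [3,3] α-oxyacylation (key step).
4. 8 ⇐ 2,4-dihydroxy-3-methylbenzaldehyde 1 by silylation, Dakin oxidation (aryl C–O), phenol-directed C–H borylation and acetylation.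
5. No ring is built; the benzene ring is bought in with 1.

Assumption: the sense of induction of the new step 6 cannot be known in advance; a first run shows which TRIP enantiomer gives the (S)-ester, and that is the one used.

**Route**

Step 1
Reactants: 1 2,4-dihydroxy-3-methylbenzaldehyde
Product: 2 2,4-bis[(tert-butyldimethylsilyl)oxy]-3-methylbenzaldehyde
Conditions: TBSCl (2.5 equiv), imidazole, DMF, rt→40 °C
Reagents that add atoms: tert-butyldimethylsilyl chloride, CC(C)(C)[Si](C)(C)Cl
Why: Standard silyl ether formation on both phenols (the hydrogen-bonded ortho OH reacts on gentle warming); no stereocentre is involved.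

Step 2
Reactants: 2 2,4-bis[(tert-butyldimethylsilyl)oxy]-3-methylbenzaldehyde
Product: 4 2,4-bis[(tert-butyldimethylsilyl)oxy]-3-methylphenol, via aryl formate 3 (not isolated)
Conditions: mCPBA (1.3 equiv), NaHCO3, CH2Cl2, 0 °C→rt; then MeOH, PPTS (cat.), rt
Reagents that add atoms: meta-chloroperoxybenzoic acid, OOC(=O)c1cccc(Cl)c1
Why: Dakin-type Baeyer–Villiger oxidation in which the electron-rich aryl group migrates, followed by mildly acidic methanolysis of the formate so that no phenoxide forms that could shift the neighbouring silyl group.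

Step 3
Reactants: 4 2,4-bis[(tert-butyldimethylsilyl)oxy]-3-methylphenol
Product: 7 2,4-bis[(tert-butyldimethylsilyl)oxy]-3-methyl-6-(4,4,5,5-tetramethyl-1,3,2-dioxaborolan-2-yl)phenol, via O-boryl phenol ester 5 (not isolated), via C,O-diboryl arene 6 (not isolated)
Conditions: HBpin (2.5 equiv), [Ir(OMe)(cod)]2 (2 mol %), 4,4'-di-tert-butyl-2,2'-bipyridine (4 mol %), cyclohexane, rt then 80 °C; MeOH work-up
Reagents that add atoms: pinacolborane, CC1(C)OBOC1(C)C
Why: Iridium-catalysed aromatic C–H borylation in which the phenol is masked in the flask as its O-Bpin ester, whose ortho C–H is borylated while the only other ring C–H is blocked by the flanking OTBS group.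

Step 4
Reactants: 7 2,4-bis[(tert-butyldimethylsilyl)oxy]-3-methyl-6-(4,4,5,5-tetramethyl-1,3,2-dioxaborolan-2-yl)phenol
Product: 8 2,4-bis[(tert-butyldimethylsilyl)oxy]-3-methyl-6-(4,4,5,5-tetramethyl-1,3,2-dioxaborolan-2-yl)phenyl acetate
Conditions: Ac2O, pyridine, DMAP (cat.), CH2Cl2, 0 °C
Reagents that add atoms: acetic anhydride, CC(=O)OC(C)=O
Why: DMAP-catalysed O-acetylation of the single free phenol puts the acetate of the target on the correct oxygen before the coupling.

Step 5
Reactants: 9 angelic acid, (2Z)-2-methylbut-2-enoic acid; 10 tert-butyl N-hydroxy-N-methylcarbamate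
Product: 13 N-methyl-O-[(2Z)-2-methylbut-2-enoyl]hydroxylamine hydrochloride, via mixed anhydride 11 (not isolated), via Boc-protected acyloxyamine 12 (not isolated)
Conditions: 2,4,6-trichlorobenzoyl chloride, Et3N, toluene, 0 °C→rt; 10, rt; aqueous wash; then HCl (4 M in dioxane), 0 °C→rt (telescoped)
Reagents that add atoms: hydrogen chloride, Cl
Why: Yamaguchi mixed-anhydride O-acylation of the N-hydroxy carbamate keeps the (Z) geometry of the angelate, and acidolysis of the Boc group gives the storable hydrochloride.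

Step 6
Reactants: 14 6-methylhept-5-en-2-one (sulcatone); 13 N-methyl-O-[(2Z)-2-methylbut-2-enoyl]hydroxylamine hydrochloride
Product: 18 (3S)-6-methyl-2-oxohept-5-en-3-yl (2Z)-2-methylbut-2-enoate, via free hydroxylamine base 15 (not isolated), via ene-hydroxylamine 16 (not isolated), via acyloxy imine 17 (not isolated)
Conditions: 13 freed as base (cold aq NaHCO3/toluene, used at once), 14 (2.5 equiv), TRIP (10 mol %, enantiomer that gives the (S)-ester chosen by trial), Amberlite CG50 (acid form), H2O (2 equiv), toluene, 0 °C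
Reagents that add atoms: water, O
Why: Proposed new method: the ketone condenses at nitrogen and tautomerises to the more substituted (E)-N-(acyloxy)enamine, which stays ion-paired and hydrogen-bonded to the chiral phosphate so that the charge-accelerated chair-like [3,3]-sigmatropic shift (N–O breaks, the acyl C=O oxygen bonds to C3) occurs on one enantioface and sets the (S) centre while delivering the intact (Z)-angelate, water hydrolyses the imine before it can tautomerise, and the weak-acid resin binds methylamine so the phosphoric acid turns over; the closest known reaction types are the racemic [3,3] α-oxyacylation of ketones by N-alkyl-O-acylhydroxylamine salts and chiral-phosphoric-acid-catalysed asymmetric [3,3] shifts of ene-hydrazines (Fischer-type indolisation run with the same resin).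

Step 7
Reactants: 18 (3S)-6-methyl-2-oxohept-5-en-3-yl (2Z)-2-methylbut-2-enoate
Product: 20 (3S)-6-methyl-2-{[(trifluoromethyl)sulfonyl]oxy}hepta-1,5-dien-3-yl (2Z)-2-methylbut-2-enoate, via potassium enolate 19 (not isolated)
Conditions: KN(SiMe3)2 (1.05 equiv), THF, −78 °C, 15 min; then Comins' reagent (1.1 equiv), −78 °C
Reagents that add atoms: Comins' reagent, N-(5-chloropyridin-2-yl)bis(trifluoromethanesulfonimide), O=S(=O)(N(c1ccc(Cl)cn1)S(=O)(=O)C(F)(F)F)C(F)(F)F
Why: Kinetic deprotonation of the unhindered methyl group by the bulky amide base and O-triflation of the enolate (enol triflate formation) leave the C3 stereocentre untouched.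

Step 8
Reactants: 20 (3S)-6-methyl-2-{[(trifluoromethyl)sulfonyl]oxy}hepta-1,5-dien-3-yl (2Z)-2-methylbut-2-enoate; 8 2,4-bis[(tert-butyldimethylsilyl)oxy]-3-methyl-6-(4,4,5,5-tetramethyl-1,3,2-dioxaborolan-2-yl)phenyl acetate
Product: 21 (3S)-2-{2-acetoxy-3,5-bis[(tert-butyldimethylsilyl)oxy]-4-methylphenyl}-6-methylhepta-1,5-dien-3-yl (2Z)-2-methylbut-2-enoate
Conditions: Pd(OAc)2 (3 mol %), SPhos (6 mol %), K3PO4 (anhydrous, powdered, 2 equiv), THF, 40 °C; 20 in slight excess (1.2 equiv)
Reagents that add atoms: none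
Why: Suzuki–Miyaura coupling in which oxidative addition of zerovalent palladium into the vinyl C–OTf bond outruns ionisation of the hindered allylic ester, and anhydrous phosphate spares the aryl acetate and silyl ethers; the stereocentre is not involved.

Step 9
Reactants: 21 (3S)-2-{2-acetoxy-3,5-bis[(tert-butyldimethylsilyl)oxy]-4-methylphenyl}-6-methylhepta-1,5-dien-3-yl (2Z)-2-methylbut-2-enoate
Product: 22 (3S)-2-(2-acetoxy-3,5-dihydroxy-4-methylphenyl)-6-methylhepta-1,5-dien-3-yl (2Z)-2-methylbut-2-enoate (CNP0147405.1)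
Conditions: TBAF (2.5 equiv), AcOH (3 equiv), THF, 0 °C
Reagents that add atoms: none
Why: Fluoride desilylation of the two aryl silyl ethers under acetic acid buffering keeps the freed phenols protonated, so the acetate does not migrate to the neighbouring oxygen and the angelate is not touched.

**Compound list**
1 | 2,4-dihydroxy-3-methylbenzaldehyde | O=Cc1ccc(O)c(C)c1O | starting material
2 | 2,4-bis[(tert-butyldimethylsilyl)oxy]-3-methylbenzaldehyde | O=Cc1ccc(O[Si](C)(C)C(C)(C)C)c(C)c1O[Si](C)(C)C(C)(C)C | intermediate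
3 | 2,4-bis[(tert-butyldimethylsilyl)oxy]-3-methylphenyl formate | O=COc1ccc(O[Si](C)(C)C(C)(C)C)c(C)c1O[Si](C)(C)C(C)(C)C | intermediate
4 | 2,4-bis[(tert-butyldimethylsilyl)oxy]-3-methylphenol | Oc1ccc(O[Si](C)(C)C(C)(C)C)c(C)c1O[Si](C)(C)C(C)(C)C | intermediate
5 | 2-{2,4-bis[(tert-butyldimethylsilyl)oxy]-3-methylphenoxy}-4,4,5,5-tetramethyl-1,3,2-dioxaborolane | CC1(C)OB(Oc2ccc(O[Si](C)(C)C(C)(C)C)c(C)c2O[Si](C)(C)C(C)(C)C)OC1(C)C | intermediate
6 | 2-{2,4-bis[(tert-butyldimethylsilyl)oxy]-3-methyl-6-(4,4,5,5-tetramethyl-1,3,2-dioxaborolan-2-yl)phenoxy}-4,4,5,5-tetramethyl-1,3,2-dioxaborolane | CC1(C)OB(Oc2c(B3OC(C)(C)C(C)(C)O3)cc(O[Si](C)(C)C(C)(C)C)c(C)c2O[Si](C)(C)C(C)(C)C)OC1(C)C | intermediate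
7 | 2,4-bis[(tert-butyldimethylsilyl)oxy]-3-methyl-6-(4,4,5,5-tetramethyl-1,3,2-dioxaborolan-2-yl)phenol | Oc1c(B2OC(C)(C)C(C)(C)O2)cc(O[Si](C)(C)C(C)(C)C)c(C)c1O[Si](C)(C)C(C)(C)C | intermediate
8 | 2,4-bis[(tert-butyldimethylsilyl)oxy]-3-methyl-6-(4,4,5,5-tetramethyl-1,3,2-dioxaborolan-2-yl)phenyl acetate | CC(=O)Oc1c(B2OC(C)(C)C(C)(C)O2)cc(O[Si](C)(C)C(C)(C)C)c(C)c1O[Si](C)(C)C(C)(C)C | intermediate
9 | angelic acid, (2Z)-2-methylbut-2-enoic acid | O=C(O)/C(C)=C\C | starting material
10 | tert-butyl N-hydroxy-N-methylcarbamate | CN(O)C(=O)OC(C)(C)C | starting material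
11 | (2Z)-2-methylbut-2-enoic 2,4,6-trichlorobenzoic anhydride | O=C(OC(=O)c1c(Cl)cc(Cl)cc1Cl)/C(C)=C\C | intermediate
12 | tert-butyl N-methyl-N-{[(2Z)-2-methylbut-2-enoyl]oxy}carbamate | CN(OC(=O)/C(C)=C\C)C(=O)OC(C)(C)C | intermediate
13 | N-methyl-O-[(2Z)-2-methylbut-2-enoyl]hydroxylamine hydrochloride | CNOC(=O)/C(C)=C\C.Cl | intermediate
14 | 6-methylhept-5-en-2-one (sulcatone) | CC(=O)CCC=C(C)C | starting material
15 | N-methyl-O-[(2Z)-2-methylbut-2-enoyl]hydroxylamine (free base) | CNOC(=O)/C(C)=C\C | intermediate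
16 | N-methyl-N-[(2E)-6-methylhepta-2,5-dien-2-yl]-O-[(2Z)-2-methylbut-2-enoyl]hydroxylamine | CN(OC(=O)/C(C)=C\C)/C(C)=C/CC=C(C)C | intermediate
17 | (3S)-6-methyl-2-(methylimino)hept-5-en-3-yl (2Z)-2-methylbut-2-enoate | C/N=C(\C)[C@H](CC=C(C)C)OC(=O)/C(C)=C\C | intermediate
18 | (3S)-6-methyl-2-oxohept-5-en-3-yl (2Z)-2-methylbut-2-enoate | CC(=O)[C@H](CC=C(C)C)OC(=O)/C(C)=C\C | intermediate
19 | potassium (3S)-6-methyl-3-{[(2Z)-2-methylbut-2-enoyl]oxy}hepta-1,5-dien-2-olate | C=C([O-])[C@H](CC=C(C)C)OC(=O)/C(C)=C\C.[K+] | intermediate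
20 | (3S)-6-methyl-2-{[(trifluoromethyl)sulfonyl]oxy}hepta-1,5-dien-3-yl (2Z)-2-methylbut-2-enoate | C=C(OS(=O)(=O)C(F)(F)F)[C@H](CC=C(C)C)OC(=O)/C(C)=C\C | intermediate
21 | (3S)-2-{2-acetoxy-3,5-bis[(tert-butyldimethylsilyl)oxy]-4-methylphenyl}-6-methylhepta-1,5-dien-3-yl (2Z)-2-methylbut-2-enoate | C=C(c1cc(O[Si](C)(C)C(C)(C)C)c(C)c(O[Si](C)(C)C(C)(C)C)c1OC(C)=O)[C@H](CC=C(C)C)OC(=O)/C(C)=C\C | intermediate
22 | (3S)-2-(2-acetoxy-3,5-dihydroxy-4-methylphenyl)-6-methylhepta-1,5-dien-3-yl (2Z)-2-methylbut-2-enoate | C=C(c1cc(O)c(C)c(O)c1OC(C)=O)[C@H](CC=C(C)C)OC(=O)/C(C)=C\C | target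

**Step count**
Total: 9 steps. Longest linear sequence: 6 steps (steps 1, 2, 3, 4, 8, 9); the side-chain branch is 5 steps (5, 6, 7, 8, 9).

**Three steps most likely to fail, with fallbacks**

Step 6 (the proposed new asymmetric α-oxyacylation). Likely problems are low enantioselectivity from an uncatalysed background [3,3] shift or an enamine E/Z mixture, some attack at the methyl carbon, and partial racemisation of imine 17 before hydrolysis. The fallback uses known chemistry and sets out from sulcatone 14. A D-proline-catalysed O-selective nitroso aldol reaction with nitrosobenzene (DMSO, rt) gives (3S)-6-methyl-3-[(phenylamino)oxy]hept-5-en-2-one F1; the D-catalyst is chosen because L-proline gives the (R) series. CuSO4 (0.3 equiv) in MeOH at 0 °C cleaves the N–O bond to (3S)-3-hydroxy-6-methylhept-5-en-2-one F2. Yamaguchi esterification of F2 with angelic acid 9 (2,4,6-trichlorobenzoyl chloride, Et3N, toluene, through mixed anhydride 11) comes back to the route at ketone 18.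

Step 7 (enol triflate from the α-acyloxy ketone). The enolate may equilibrate towards C3 (racemisation), or attack its own ester (acyl shift). The fallback sets out from sulcatone 14 and carries the oxygen as a silyl ether through the basic step. The hydroxy ketone F2 of the fallback above is silylated (TESCl, imidazole, CH2Cl2) to (3S)-6-methyl-3-[(triethylsilyl)oxy]hept-5-en-2-one F3. KN(SiMe3)2 at −78 °C gives potassium (3S)-6-methyl-3-[(triethylsilyl)oxy]hepta-1,5-dien-2-olate F4, which Comins' reagent converts into (3S)-6-methyl-3-[(triethylsilyl)oxy]hepta-1,5-dien-2-yl trifluoromethanesulfonate F5. AcOH/THF/H2O removes the silyl group to give (3S)-3-hydroxy-6-methylhepta-1,5-dien-2-yl trifluoromethanesulfonate F6. Yamaguchi esterification of F6 with angelic acid 9 comes back to the route at triflate 20.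

Step 8 (Suzuki–Miyaura coupling). The aryl acetate may be cleaved by the base, boron-to-palladium transfer of the pinacol ester may be slow without water, and prolonged contact with zerovalent palladium could ionise the allylic angelate (racemisation or 1,3-shift). The fallback sets out from boronate 8 and replaces the coupling by a base-free Negishi reaction at room temperature. Ipso-iododeboronation (NaI, TsN(Cl)Na, aqueous THF, rt) gives 2,4-bis[(tert-butyldimethylsilyl)oxy]-6-iodo-3-methylphenyl acetate F7. Acetoxy-assisted zinc insertion (Zn dust, LiCl, THF, 25–40 °C) gives {2-acetoxy-3,5-bis[(tert-butyldimethylsilyl)oxy]-4-methylphenyl}zinc iodide F8. Coupling of F8 with triflate 20 (Pd(OAc)2, SPhos, THF, rt) comes back to the route at 21.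

**Further compounds**
F1 | step 6 | (3S)-6-methyl-3-[(phenylamino)oxy]hept-5-en-2-one | CC(=O)[C@H](CC=C(C)C)ONc1ccccc1
F2 | step 6 | (3S)-3-hydroxy-6-methylhept-5-en-2-one | CC(=O)[C@H](CC=C(C)C)O
F3 | step 7 | (3S)-6-methyl-3-[(triethylsilyl)oxy]hept-5-en-2-one | CC(=O)[C@H](CC=C(C)C)O[Si](CC)(CC)CC
F4 | step 7 | potassium (3S)-6-methyl-3-[(triethylsilyl)oxy]hepta-1,5-dien-2-olate | C=C([O-])[C@H](CC=C(C)C)O[Si](CC)(CC)CC.[K+]
F5 | step 7 | (3S)-6-methyl-3-[(triethylsilyl)oxy]hepta-1,5-dien-2-yl trifluoromethanesulfonate | C=C(OS(=O)(=O)C(F)(F)F)[C@H](CC=C(C)C)O[Si](CC)(CC)CC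
F6 | step 7 | (3S)-3-hydroxy-6-methylhepta-1,5-dien-2-yl trifluoromethanesulfonate | C=C(OS(=O)(=O)C(F)(F)F)[C@H](CC=C(C)C)O
F7 | step 8 | 2,4-bis[(tert-butyldimethylsilyl)oxy]-6-iodo-3-methylphenyl acetate | CC(=O)Oc1c(I)cc(O[Si](C)(C)C(C)(C)C)c(C)c1O[Si](C)(C)C(C)(C)C
F8 | step 8 | {2-acetoxy-3,5-bis[(tert-butyldimethylsilyl)oxy]-4-methylphenyl}zinc iodide | CC(=O)Oc1c([Zn]I)cc(O[Si](C)(C)C(C)(C)C)c(C)c1O[Si](C)(C)C(C)(C)C
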